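A ratio, target gained per partner lost, has no time in it, so it can be read from a flask that has stopped.

the same everywhere: starting material 0.051 M; partner 0.0612 M

| flask | second substrate | temperature | remark | time |
|---|---|---|---|---|
| Thursday's | 0.0102 M | 20 °C | the very flask that is asked about, followed so far |  |
| Friday's | 0.0051 M | 15 °C | run made earlier |  |
| flask | 0.0102 M | 20 °C |  | 30 min |

- Thursday's (time / min: target / %): 8.00: 79; 15.0: 78; 25.0: 80; 30.0: 82
- Friday's (time / min: target / %): 2.50: 68; 5.00: 77; 8.00: 81; 10.0: 86

(readings scatter by 2 percentage points)

- teal: change nothing and wait 10 min more
- violet: at 30 min add partner, 100% of the amount charged, then wait 10 min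
- ochre: at 30 min raise the temperature by 15 K, then wait 10 min
- blue: at 30 min take out 90% of the target then present, then wait 10 min

- target, in percent of the starting material first charged, at 30 min
- what to do for the largest gain in target; "none" if nothing gains more than 2 percentage points (teal / violet / ochre / blue / none)
- target present, with what was taken out counted in, in percent of the starting material first charged, after teal
- target present, with what was taken out counted in, in percent of the starting material first charged, after violet

- removed target is counted in
- the earlier runs were read with a standard deviation of 2 percentage points
- additions bring no volume worth counting

Thursday's flask reads flat, with a mean of 79.8% from 8.00 min to 30.0 min, and two chemists dispute why. The first takes partner as the limiting reagent in Thursday's flask, and reckons 0.665 for the partner yield, the target made per partner charged. Friday's flask, colder and with half the second substrate, read 86% at 10.0 min, which gives a reading of 0.717 for the same ratio, so the first chemist holds that second substrate takes a share of partner.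

The second chemist says Thursday's flask has reached a balance, first order each way. On that view, partner still stands there at 0.402 of the starting material charge, and the colder Friday flask simply lies further toward target.

My own reckoning follows the first chemist. On the partner yield, violet's fresh partner is reckoned to carry 79.8% of the charge, more than the missing 20.2%, so this reckoning puts violet at the whole charge, higher than the forecast's central figure for violet.

The forecast takes the first side: 80% (78.5% to 81.5%) now, violet as the best choice, 80.5% (78.5% to 83%) after teal and 96% (82% to 100%) after violet. In its words, “Waiting or heating does little.”

The simulation gives 80.2% now, 79.9% after teal and 98.4% after violet, so violet gains 18 percentage points.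

    starting material + partner → target (k = 0.300 M⁻¹ s⁻¹, Ea = 39.0 kJ mol⁻¹)
    second substrate + partner → second product (k = 10.0 M⁻¹ s⁻¹, Ea = 48.0 kJ mol⁻¹)
    target → over-reaction product (k = 7.70 × 10⁻⁶ s⁻¹, Ea = 96.0 kJ mol⁻¹)
    partner → decomposed reagent (k = 0.00180 s⁻¹, Ea = 95.0 kJ mol⁻¹)
    2 second substrate → homo dimer (k = 3.00 M⁻¹ s⁻¹, Ea = 38.0 kJ mol⁻¹)
    (constants at 20 °C)

The first chemist is right: at 30.0 min this flask holds 0.0058% of its partner charge beside 19% of its starting material. The second chemist's view keeps the readings: first order each way, starting material with partner, fits them with a misfit of 1.1 scatter units. The partner yield, applied to a neighbour flask charged with 0.471 equiv of partner, gives 31.3%, and that neighbour shows 25.7%. This flask is not at rest: left until 300 min, it keeps 18.7% of starting material, while over-reaction product reaches 10.5% and target falls to 70.8%.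

All runs were generated by integration for substances that don't exist, noise included.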